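**Retrosynthetic overview**
1. Target ⇒ the C8 ketone is installed last, by electrochemical allylic C–H oxidation of the 8-deoxo diester that already carries the exocyclic C7=C11 alkene.
2. 8-Deoxo diester ⇒ eudesm-7(11)-ene-3α,4α-diol + (2R,3S)-3-acetoxy-2-hydroxy-2-methylbutanoic acid (C3 ester first, then C4 acetate).
3. Diol ⇒ α-face dihydroxylation of selina-3,7(11)-diene ⇒ enol triflate from dissolving-metal reduction of a 4-methyl-Δ4-3-octalone (sets the trans ring fusion).
4. Ring order: ring B is bought as (S)-carvone; ring A is annulated onto it (Mukaiyama–Michael/aldol with ethyl vinyl ketone). The carvone stereocentre fixes C10 and is then erased as C7=C11.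
5. Acid ⇒ chelation-controlled vinyl addition to (S)-3-(benzyloxy)butan-2-one (from L-lactic acid), then oxidative cleavage of the vinyl group.

Assumption: eudesmane numbering (C1–C15; C14 = methyl on C10, C15 = methyl on C4) and α/β face descriptors are used in names, and O-benzyl-L-lactic acid is taken as a purchasable derivative of L-lactic acid.

**Route**

Step 1
Reactants: 1 (S)-(+)-carvone
Product: 2 triethyl{[(5S)-2-methyl-5-(prop-1-en-2-yl)cyclohex-1-en-1-yl]oxy}silane
Conditions: Et3SiH (1.1 equiv), RhCl(PPh3)3 (0.5 mol %), THF, 50 °C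
Reagents that add atoms: triethylsilane, CC[SiH](CC)CC
Why: Rhodium-catalysed 1,4-hydrosilylation of the enone gives the tetrasubstituted silyl enol ether regiospecifically and leaves the C5 stereocentre and the isopropenyl group untouched.

Step 2
Reactants: 2 triethyl{[(5S)-2-methyl-5-(prop-1-en-2-yl)cyclohex-1-en-1-yl]oxy}silane; 3 pent-1-en-3-one (ethyl vinyl ketone)
Product: 5 (4aS,7S)-1,4a-dimethyl-7-(prop-1-en-2-yl)-4,4a,5,6,7,8-hexahydronaphthalen-2(3H)-one, via 1,5-diketone 4 (not isolated)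
Conditions: BF3·OEt2 (1 equiv), i-PrOH (1 equiv), MeNO2/CH2Cl2, −78 → −20 °C; aqueous work-up; then KOH, MeOH, 65 °C
Reagents that add atoms: none
Why: Mukaiyama–Michael addition then intramolecular aldol condensation (Robinson annulation), in which the enone adds axially on the face cis to the equatorial isopropenyl group, so the new quaternary centre (C10) carries its methyl trans to isopropenyl (expected about 5:1, minor isomer removed after cyclisation).

Step 3
Reactants: 5 (4aS,7S)-1,4a-dimethyl-7-(prop-1-en-2-yl)-4,4a,5,6,7,8-hexahydronaphthalen-2(3H)-one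
Product: 7 (4aS,7S,8aR)-1,4a-dimethyl-7-(prop-1-en-2-yl)-3,4,4a,5,6,7,8,8a-octahydronaphthalen-2-yl trifluoromethanesulfonate, via lithium enolate 6 (not isolated)
Conditions: Li (2.2 equiv), liquid NH3/THF, t-BuOH (1 equiv), −78 °C; NH3 evaporated; PhNTf2 (1.2 equiv), THF, 0 °C → rt
Reagents that add atoms: N-phenylbis(trifluoromethanesulfonimide), O=S(=O)(N(c1ccccc1)S(=O)(=O)C(F)(F)F)C(F)(F)F
Why: Dissolving-metal enone reduction with axial protonation at C5 gives the trans ring fusion (5α-H), and the regiodefined C3(O)=C4 enolate is trapped on oxygen as the enol triflate (reductive triflation).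

Step 4
Reactants: 7 (4aS,7S,8aR)-1,4a-dimethyl-7-(prop-1-en-2-yl)-3,4,4a,5,6,7,8,8a-octahydronaphthalen-2-yl trifluoromethanesulfonate
Product: 8 (4aS,8aR)-1,4a-dimethyl-7-(propan-2-ylidene)-3,4,4a,5,6,7,8,8a-octahydronaphthalen-2-yl trifluoromethanesulfonate
Conditions: Co(salen)Cl (3 mol %; salen = achiral N,N'-ethylenebis(3,5-di-tert-butylsalicylideneiminate)), PhSiH3 (6 mol %), benzene, rt
Reagents that add atoms: none
Why: Cobalt hydride hydrogen-atom-transfer alkene isomerisation moves the 1,1-disubstituted isopropenyl double bond to the tetrasubstituted C7=C11 position, the electron-poor enol triflate being inert, and the C7 stereocentre, no longer needed, is erased.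

Step 5
Reactants: 8 (4aS,8aR)-1,4a-dimethyl-7-(propan-2-ylidene)-3,4,4a,5,6,7,8,8a-octahydronaphthalen-2-yl trifluoromethanesulfonate
Product: 9 (4aR,8aR)-5,8a-dimethyl-3-(propan-2-ylidene)-1,2,3,4,4a,7,8,8a-octahydronaphthalene [selina-3,7(11)-diene]
Conditions: Pd(OAc)2 (5 mol %), PPh3 (10 mol %), HCO2H (2 equiv), n-Bu3N (3 equiv), DMF, 60 °C
Reagents that add atoms: none
Why: Palladium-catalysed formate reduction of the enol triflate replaces OTf by H and leaves the C3=C4 double bond exactly where the enolate placed it.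

Step 6
Reactants: 9 (4aR,8aR)-5,8a-dimethyl-3-(propan-2-ylidene)-1,2,3,4,4a,7,8,8a-octahydronaphthalene
Product: 10 (1S,2R,4aS,8aR)-1,4a-dimethyl-7-(propan-2-ylidene)decahydronaphthalene-1,2-diol [eudesm-7(11)-ene-3α,4α-diol]
Conditions: OsO4 (2 mol %), NMO (1.1 equiv), acetone/H2O 8:1, 0 °C → rt
Reagents that add atoms: osmium tetroxide, O=[Os](=O)(=O)=O; N-methylmorpholine N-oxide, C[N+]1([O-])CCOCC1; water, O
Why: Upjohn dihydroxylation adds to the trisubstituted C3=C4 bond from the α-face, opposite the axial C10 methyl, giving the cis-3α,4α-diol with the C4 methyl β, while the tetrasubstituted C7=C11 bond reacts far more slowly.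

Step 7
Reactants: 11 (S)-2-(benzyloxy)propanoic acid (O-benzyl-L-lactic acid)
Product: 12 (S)-3-(benzyloxy)butan-2-one
Conditions: MeLi (2.2 equiv), THF, −78 → 0 °C; inverse quench into cold aq NH4Cl
Reagents that add atoms: methyllithium, [Li]C
Why: Organolithium addition to the lithium carboxylate stops at the stable gem-diolate and gives the methyl ketone on work-up without touching the α-stereocentre.

Step 8
Reactants: 12 (S)-3-(benzyloxy)butan-2-one
Product: 13 (3S,4S)-4-(benzyloxy)-3-methylpent-1-en-3-ol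
Conditions: CH2=CHMgBr (1.5 equiv), THF, −78 °C
Reagents that add atoms: vinylmagnesium bromide, C=C[Mg]Br
Why: Cram-chelate Grignard addition, in which magnesium bridges the ketone and benzyloxy oxygens and vinyl attacks from the side of the small hydrogen, sets the tertiary carbinol (the later 2R centre) syn to the lactate-derived centre.

Step 9
Reactants: 13 (3S,4S)-4-(benzyloxy)-3-methylpent-1-en-3-ol
Product: 15 (2R,3S)-3-(benzyloxy)-2-hydroxy-2-methylbutanoic acid, via hydroxy aldehyde 14 (not isolated)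
Conditions: O3, CH2Cl2/MeOH, −78 °C; Me2S; then NaClO2, NaH2PO4, 2-methylbut-2-ene, t-BuOH/H2O, 0 °C → rt
Reagents that add atoms: ozone, [O-][O+]=O; sodium chlorite, [Na+].[O-]Cl=O
Why: Ozonolysis with reductive work-up followed by Pinnick oxidation turns the vinyl group into the carboxylic acid, and neither stereocentre can epimerise because the α-carbon is quaternary.

Step 10
Reactants: 15 (2R,3S)-3-(benzyloxy)-2-hydroxy-2-methylbutanoic acid
Product: 17 (2R,3S)-3-acetoxy-2-hydroxy-2-methylbutanoic acid, via dihydroxy acid 16 (not isolated)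
Conditions: H2 (1 atm), Pd/C (10 % Pd), EtOAc, rt; filtered; then Ac2O (2.5 equiv), pyridine, 0 °C → rt; aqueous work-up
Reagents that add atoms: acetic anhydride, CC(=O)OC(C)=O
Why: Hydrogenolysis of the benzyl ether then selective acetylation of the secondary hydroxyl, the tertiary α-hydroxyl being unreactive at room temperature and the mixed anhydride hydrolysing on work-up.

Step 11
Reactants: 17 (2R,3S)-3-acetoxy-2-hydroxy-2-methylbutanoic acid; 10 (1S,2R,4aS,8aR)-1,4a-dimethyl-7-(propan-2-ylidene)decahydronaphthalene-1,2-diol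
Product: 20 (3α,4α)-4-hydroxyeudesm-7(11)-en-3-yl (2R,3S)-3-acetoxy-2-methyl-2-[(trimethylsilyl)oxy]butanoate, via bis-silylated acid 18 (not isolated), via acid chloride 19 (not isolated)
Conditions: 17, Me3SiCl (2.2 equiv), Et3N (2.3 equiv), CH2Cl2, 0 °C; (COCl)2 (1.1 equiv), DMF (cat.), 0 °C → rt; volatiles removed; then 10, DMAP (1.5 equiv), pyridine, CH2Cl2, 40 °C
Reagents that add atoms: chlorotrimethylsilane, C[Si](C)(C)Cl
Why: DMAP-catalysed acylation by an acid chloride made under neutral conditions from the silyl ester esterifies only the secondary axial 3α-hydroxyl of the cis-diol, while the trimethylsilyl ether masks the tertiary α-hydroxyl of the acid.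

Step 12
Reactants: 20 (3α,4α)-4-hydroxyeudesm-7(11)-en-3-yl (2R,3S)-3-acetoxy-2-methyl-2-[(trimethylsilyl)oxy]butanoate
Product: 22 (3α,4α)-4-acetoxyeudesm-7(11)-en-3-yl (2R,3S)-3-acetoxy-2-hydroxy-2-methylbutanoate, via silyl ether acetate 21 (not isolated)
Conditions: Ac2O (5 equiv), DMAP (2 equiv), Et3N, CH2Cl2, 40 °C; then 1 M aq HCl/THF, 0 °C
Reagents that add atoms: acetic anhydride, CC(=O)OC(C)=O
Why: DMAP-catalysed acetylation of the remaining tertiary 4α-hydroxyl (the side-chain tertiary hydroxyl is blocked as its silyl ether) followed by mild acid hydrolysis of the silyl ether, with no stereocentre involved.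

Step 13
Reactants: 22 (3α,4α)-4-acetoxyeudesm-7(11)-en-3-yl (2R,3S)-3-acetoxy-2-hydroxy-2-methylbutanoate
Product: 23 (3α,4α)-4-acetoxy-8-oxoeudesm-7(11)-en-3-yl (2R,3S)-3-acetoxy-2-hydroxy-2-methylbutanoate (CNP0134046.2)
Conditions: undivided cell, reticulated vitreous carbon anode and cathode, constant current (10 mA per mmol), N-hydroxytetrachlorophthalimide (20 mol %), t-BuOOH (1.5 equiv), pyridine (2 equiv), LiClO4 (0.1 M), acetone, rt
Reagents that add atoms: tert-butyl hydroperoxide, CC(C)(C)OO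
Why: Proposed new method: site-selective electrochemical allylic C–H oxidation of a tetrasubstituted exocyclic alkene, in which anodically generated tetrachlorophthalimide N-oxyl abstracts the axial C8–H (C6–H is shielded by the axial 4β- and 10β-methyls and the 4α-acetate, and the methyl C–H bonds are primary), the C8/C11 allyl radical is trapped at its secondary terminus by t-BuOO• and pyridine-mediated Kornblum–DeLaMare-type loss of t-BuOH gives the conjugated C8 ketone; the closest known reaction type is N-oxyl-mediated electrochemical allylic C–H oxidation of trisubstituted cyclic alkenes to enones, which has not been shown for tetrasubstituted alkylidene rings or for choosing between two flanking CH2 groups.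

**Compound list**
1 | (S)-(+)-carvone, (5S)-2-methyl-5-(prop-1-en-2-yl)cyclohex-2-en-1-one | CC1=CC[C@H](C(C)=C)CC1=O | starting material
2 | triethyl{[(5S)-2-methyl-5-(prop-1-en-2-yl)cyclohex-1-en-1-yl]oxy}silane | CC1=C(O[Si](CC)(CC)CC)C[C@@H](C(C)=C)CC1 | intermediate
3 | pent-1-en-3-one (ethyl vinyl ketone) | CCC(=O)C=C | starting material
4 | (2S,5S)-2-methyl-2-(3-oxopentyl)-5-(prop-1-en-2-yl)cyclohexan-1-one | CCC(=O)CC[C@]1(C)CC[C@H](C(C)=C)CC1=O | intermediate
5 | (4aS,7S)-1,4a-dimethyl-7-(prop-1-en-2-yl)-4,4a,5,6,7,8-hexahydronaphthalen-2(3H)-one (7-epi-α-cyperone; 10β-CH3, 7α-isopropenyl) | O=C1CC[C@]2(C)CC[C@H](C(C)=C)CC2=C1C | intermediate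
6 | lithium (4aS,7S,8aR)-1,4a-dimethyl-7-(prop-1-en-2-yl)-3,4,4a,5,6,7,8,8a-octahydronaphthalen-2-olate | CC1=C([O-])CC[C@]2(C)CC[C@H](C(C)=C)C[C@@H]12.[Li+] | intermediate
7 | (4aS,7S,8aR)-1,4a-dimethyl-7-(prop-1-en-2-yl)-3,4,4a,5,6,7,8,8a-octahydronaphthalen-2-yl trifluoromethanesulfonate (trans-fused, 5α-H) | CC1=C(OS(=O)(=O)C(F)(F)F)CC[C@]2(C)CC[C@H](C(C)=C)C[C@@H]12 | intermediate
8 | (4aS,8aR)-1,4a-dimethyl-7-(propan-2-ylidene)-3,4,4a,5,6,7,8,8a-octahydronaphthalen-2-yl trifluoromethanesulfonate | CC1=C(OS(=O)(=O)C(F)(F)F)CC[C@]2(C)CCC(=C(C)C)C[C@@H]12 | intermediate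
9 | (4aR,8aR)-5,8a-dimethyl-3-(propan-2-ylidene)-1,2,3,4,4a,7,8,8a-octahydronaphthalene [selina-3,7(11)-diene] | CC1=CCC[C@]2(C)CCC(=C(C)C)C[C@@H]12 | intermediate
10 | (1S,2R,4aS,8aR)-1,4a-dimethyl-7-(propan-2-ylidene)decahydronaphthalene-1,2-diol [eudesm-7(11)-ene-3α,4α-diol; 4β-CH3, 5α-H, 10β-CH3] | O[C@@H]1CC[C@]2(C)CCC(=C(C)C)C[C@H]2[C@]1(C)O | intermediate
11 | (S)-2-(benzyloxy)propanoic acid (O-benzyl-L-lactic acid) | C[C@H](OCc1ccccc1)C(=O)O | starting material
12 | (S)-3-(benzyloxy)butan-2-one | C[C@H](OCc1ccccc1)C(C)=O | intermediate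
13 | (3S,4S)-4-(benzyloxy)-3-methylpent-1-en-3-ol | C[C@H](OCc1ccccc1)[C@@](C)(O)C=C | intermediate
14 | (2R,3S)-3-(benzyloxy)-2-hydroxy-2-methylbutanal | C[C@H](OCc1ccccc1)[C@@](C)(O)C=O | intermediate
15 | (2R,3S)-3-(benzyloxy)-2-hydroxy-2-methylbutanoic acid | C[C@H](OCc1ccccc1)[C@@](C)(O)C(=O)O | intermediate
16 | (2R,3S)-2,3-dihydroxy-2-methylbutanoic acid | C[C@H](O)[C@@](C)(O)C(=O)O | intermediate
17 | (2R,3S)-3-acetoxy-2-hydroxy-2-methylbutanoic acid | CC(=O)O[C@@H](C)[C@@](C)(O)C(=O)O | intermediate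
18 | trimethylsilyl (2R,3S)-3-acetoxy-2-methyl-2-[(trimethylsilyl)oxy]butanoate | CC(=O)O[C@@H](C)[C@@](C)(O[Si](C)(C)C)C(=O)O[Si](C)(C)C | intermediate
19 | (2R,3S)-3-acetoxy-2-methyl-2-[(trimethylsilyl)oxy]butanoyl chloride | CC(=O)O[C@@H](C)[C@@](C)(O[Si](C)(C)C)C(Cl)=O | intermediate
20 | (3α,4α)-4-hydroxyeudesm-7(11)-en-3-yl (2R,3S)-3-acetoxy-2-methyl-2-[(trimethylsilyl)oxy]butanoate | CC(=O)O[C@@H](C)[C@@](C)(O[Si](C)(C)C)C(=O)O[C@@H]1CC[C@]2(C)CCC(=C(C)C)C[C@H]2[C@]1(C)O | intermediate
21 | (3α,4α)-4-acetoxyeudesm-7(11)-en-3-yl (2R,3S)-3-acetoxy-2-methyl-2-[(trimethylsilyl)oxy]butanoate | CC(=O)O[C@@H](C)[C@@](C)(O[Si](C)(C)C)C(=O)O[C@@H]1CC[C@]2(C)CCC(=C(C)C)C[C@H]2[C@]1(C)OC(C)=O | intermediate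
22 | (3α,4α)-4-acetoxyeudesm-7(11)-en-3-yl (2R,3S)-3-acetoxy-2-hydroxy-2-methylbutanoate | CC(=O)O[C@@H](C)[C@@](C)(O)C(=O)O[C@@H]1CC[C@]2(C)CCC(=C(C)C)C[C@H]2[C@]1(C)OC(C)=O | intermediate
23 | (3α,4α)-4-acetoxy-8-oxoeudesm-7(11)-en-3-yl (2R,3S)-3-acetoxy-2-hydroxy-2-methylbutanoate; ring centres 3R,4S,5R,10R (CNP0134046.2) | CC(=O)O[C@@H](C)[C@@](C)(O)C(=O)O[C@@H]1CC[C@]2(C)CC(=O)C(=C(C)C)C[C@H]2[C@]1(C)OC(C)=O | target

**Step count and risks**

Total step count: 13 (six on the terpenoid core, four on the acid, three after convergence).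
Longest linear sequence: 9 (steps 1–6, then 11–13).

The three steps most likely to fail:

Step 13 (the proposed new electrochemical oxidation). The risks are competing abstraction at C6 or at the allylic methyls, and incomplete conversion. The fallback uses known chemistry, sets out from 22 and comes back at 23. Riley-type allylic hydroxylation with SeO2 (0.5 equiv)/t-BuOOH in CH2Cl2 at rt proceeds by an ene reaction and [2,3]-sigmatropic shift, which favours ring CH2 over CH3 and the less hindered C8. It gives the allylic alcohol (3α,4α)-4-acetoxy-8-hydroxyeudesm-7(11)-en-3-yl (2R,3S)-3-acetoxy-2-hydroxy-2-methylbutanoate F1 (both C8 epimers). Dess–Martin periodinane in CH2Cl2 then oxidises it to 23.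

Step 11 (esterification of the hindered axial 3α-hydroxyl with an α-quaternary acyl donor). The fallback sets out from 10 and comes back at 20. Bu2SnO in toluene at reflux with azeotropic removal of water converts 10 into the cyclic dibutylstannylene acetal of eudesm-7(11)-ene-3α,4α-diol F2, in which the secondary C3 oxygen is the activated nucleophile. F2 is acylated by acid chloride 19 in CH2Cl2 at rt, and hydrolytic work-up gives 20.

Step 4 (radical isomerisation to the tetrasubstituted alkene; it may stall or drift to endocyclic isomers). The fallback sets out from 7 and comes back at 8. Dry HCl in CH2Cl2 at −30 °C adds to the isopropenyl group in the Markovnikov sense to give the tertiary chloride (4aS,7S,8aR)-7-(2-chloropropan-2-yl)-1,4a-dimethyl-3,4,4a,5,6,7,8,8a-octahydronaphthalen-2-yl trifluoromethanesulfonate F3. Saytzeff dehydrochlorination with LiBr/Li2CO3 in DMF at 110 °C then gives 8; any isopropenyl isomer 7 that re-forms is recycled.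

Further compounds
F1 | step 13 | (3α,4α)-4-acetoxy-8-hydroxyeudesm-7(11)-en-3-yl (2R,3S)-3-acetoxy-2-hydroxy-2-methylbutanoate (C8 epimers) | CC(=O)O[C@@H](C)[C@@](C)(O)C(=O)O[C@@H]1CC[C@]2(C)CC(O)C(=C(C)C)C[C@H]2[C@]1(C)OC(C)=O
F2 | step 11 | dibutylstannylene acetal of eudesm-7(11)-ene-3α,4α-diol (2,2-dibutyl-1,3,2-dioxastannolane fused at O3/O4) | CCCC[Sn]1(CCCC)O[C@@H]2CC[C@]3(C)CCC(=C(C)C)C[C@H]3[C@]2(C)O1
F3 | step 4 | (4aS,7S,8aR)-7-(2-chloropropan-2-yl)-1,4a-dimethyl-3,4,4a,5,6,7,8,8a-octahydronaphthalen-2-yl trifluoromethanesulfonate | CC1=C(OS(=O)(=O)C(F)(F)F)CC[C@]2(C)CC[C@H](C(C)(C)Cl)C[C@@H]12
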